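The vessel is a stirred flask in which starting material and reagent make product and by-product, while two reagent can also join to homo dimer. The five flasks differ in when the starting material arrives and how cold it is.

| setting | cedar | birch | larch | alder | maple |
|---|---|---|---|---|---|
| starting material | 0.20 M (fed, over 2.5 h) | 0.20 M (fed, over 2.5 h) | 0.20 M | 0.20 M | 0.20 M (in portions, 3, over 2.5 h) |
| reagent | 1.00 equiv | 1.00 equiv | 1.00 equiv | 1.00 equiv | 1.00 equiv |
| time | 6.0 h | 6.0 h | 6.0 h | 6.0 h | 6.0 h |
| remark | the addition at −15 °C, then warmed to 5 °C; the feed brings no volume worth counting | all else is in the flask from the start; the feed brings no volume worth counting | everything together at the start | everything together at the start at −15 °C, warmed to 5 °C at 2.5 h | first portion at the start, last at 2.5 h |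
| temperature |  | 5 °C | 5 °C |  | 5 °C |

- for a step with 2 of a species take k times the square, and two of it per event
- all constants are for 5 °C and move with temperature by the activation energies

1. which flask leads in amount of product, in percent of the starting material charged ("all alike" within 1.5 percentage points) (cedar / birch / larch / alder / maple / all alike)
2. how much product is there at the end, in percent of the starting material charged: cedar
3. how much product is there at the end, in percent of the starting material charged: birch
4. how much product is there at the end, in percent of the starting material charged: larch
5. how much product is there at the end, in percent of the starting material charged: alder
6. how much product is there at the end, in percent of the starting material charged: maple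

I reckoned with one number: the reagent level at which, with starting material at its full charge, the two steps consume reagent equally fast. This is the crossing concentration 0.0243 M, the product-making constant times the starting material over twice the dimer constant. Reagent began at 0.200 M, higher than the crossing, so I expected dimer formation to take the larger share of reagent at first. With starting material held constant, the product step is pseudo-first-order in reagent, with constant 0.102 /h. Product made is then the crossing times ln(1 + (reagent at the start of contact / crossing) × (1 − exp(−constant × time))).

I solved two extreme versions at 5 °C. In the early one, the full charge of starting material stands there from the start and never falls, which gives 19.0% at 6.0 h. In the late one, reagent waits by itself for 2.5 h, longer than its first dimerisation half-life of 1.19 h, and falls to 0.0645 M. The full charge then arrives at once, which gives 7.12%. Larch has the early timing with a falling starting material, so I placed it just under the early figure. Birch and maple get their starting material sooner than the late version does, so I placed them between the two figures. For cedar and alder I reckoned no figure. Dimerisation has the higher activation energy, 65.0 kJ/mol against 51.0 kJ/mol, so I expected cold to spare reagent and put both above birch and maple. Alder has its whole charge of starting material there from the start and cedar does not, and I put alder ahead of cedar. I put both below larch as a judgement, with no figure behind it.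

The forecast named larch as leader, with cedar 14.3%, birch 12%, larch 17.5%, alder 16% and maple 12.4%, holding that “anything that delays the starting material while reagent is burning away” loses product.

The simulation put larch in the lead and gave cedar 14.1%, birch 11.3%, larch 17.5%, alder 15.8% and maple 11.8%, so larch stood under the early figure and birch above the late one.

    starting material + reagent → product + by-product (k1 = 0.51 /M/h, Ea1 = 51.0 kJ/mol)
    2 reagent → homo dimer (k2 = 2.1 /M/h, Ea2 = 65.0 kJ/mol)
    (constants at 5 °C)

Birch left until 15 h is the neighbouring flask. With the same crossing, the early version gives 24.4% and the late version 13.0%. That birch flask gave 16.4% product, between the two. Its reagent stood at 3.4% of charge, which is 0.00680 M, below the crossing, with 84% of the starting material still there.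

(The numbers were drawn at random within sensible limits.)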